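The earlier runs and the new flask are calculated from invented constants; the scatter is artificial.

The more initiator a run got, the more starting material went missing: over the last three readings, product plus starting material falls short of the charge by 20.3% on Saturday's run, 33.3% on Friday's and 47.0% on Sunday's. Twice the loadings gives 19.4%, 32.0% and 50.0%, which is close. That fits the steps: one initiator gives two initiating radicals, each takes one starting material into a first chain carrier, and such carriers finish as ended chains A.

| setting | Saturday's | Friday's | Sunday's | violet | green | ochre |
|---|---|---|---|---|---|---|
| starting material | 0.62 M | 0.62 M | 0.62 M | 0.62 M | 0.62 M | 0.62 M |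
| reagent | 1 equiv | 1 equiv | 1 equiv | 1.00 equiv | 1.00 equiv | 1.00 equiv |
| initiator | 9.7 mol% | 16 mol% | 25 mol% | 8 mol% | 15 mol% | 30 mol% |
| radical scavenger | 0.2 mol% | 0.2 mol% | 0.2 mol% | 0.2 mol% | 0.2 mol% | 0.2 mol% |
| remark | run made earlier | run made earlier | run made earlier |  |  |  |
| time |  |  |  | 8.0 h | 8.0 h | 8.0 h |

| run | time / h | product / % | starting material / % |
|---|---|---|---|
| Saturday's | 1.00 | 33 | 52 |
| Saturday's | 2.50 | 48 | 35 |
| Saturday's | 3.00 | 45 | 33 |
| Saturday's | 5.00 | 50 | 33 |
| Saturday's | 6.00 | 48 | 30 |
| Friday's | 0.500 | 28 | 57 |
| Friday's | 1.33 | 44 | 25 |
| Friday's | 2.50 | 52 | 16 |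
| Friday's | 4.00 | 51 | 14 |
| Friday's | 6.00 | 56 | 11 |
| Sunday's | 1.00 | 41 | 16 |
| Sunday's | 2.50 | 52 | 0 |
| Sunday's | 3.00 | 50 | 2 |
| Sunday's | 5.00 | 51 | 2 |
| Sunday's | 6.00 | 51 | 3 |

(readings scatter by 1.5 percentage points)

- percentages count the starting material that a species holds: one ended chains A counts as two
- steps under discussion: starting material + second chain carrier -> by-product + first chain carrier; starting material + initiating radical -> capped initiator + first chain carrier; initiator -> 2 initiating radical; second chain carrier + radical scavenger -> ended chains B; reagent + first chain carrier <-> product + second chain carrier; 2 first chain carrier -> ended chains A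
- "hardly changes" means that all values lie within two and a half points (for a concentration: within two and a half percent of the largest)

- amount of product at the end, in percent of the starting material charged for violet, green, ochre, in this order
- how that number moves from the first to the last of them (rises, then falls / rises all the way / falls, then rises / falls all the way / hardly changes)

For you at the bench: violet should lose 16.0% of its starting material to ended chains A, twice its loading; call this share the toll, the termination loss, so product plus starting material left should come to 84.0%. Green's toll is 30.0%. Leave the flasks alone until 8.0 h: Saturday's product reads 48% at 2.50 h and 48% at 6.00 h.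

Starting material left averages 32.0% on Saturday's run and 13.7% on Friday's. That fall is 2.91 times the rise in loading between those runs. So my reckoning leaves 36.9% in violet and 16.6% in green, which gives 47.1% and 53.4% of product. Ochre's toll of 60.0% would leave 40.0%, but Sunday's run already ends with 3% of starting material, so the toll may stop short; I expect ochre between that figure and Sunday's 51%.

The forecast says 45%, 53% and 45%, rises, then falls, since “At high loading, starting material runs out, so termination losses set the limit.”

The flasks give 46.7%, 54.9% and 47.7%: the row rises, then falls, turning at 19 mol%.

    starting material + second chain carrier → by-product + first chain carrier (k = 56000 M⁻¹ min⁻¹)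
    starting material + initiating radical → capped initiator + first chain carrier (k = 50000 M⁻¹ s⁻¹)
    initiator → 2 initiating radical (k = 0.0260 min⁻¹)
    second chain carrier + radical scavenger → ended chains B (k = 1.80 × 10⁶ M⁻¹ s⁻¹)
    reagent + first chain carrier ⇌ product + second chain carrier (K = 2.30, k = 22000 M⁻¹ min⁻¹)
    2 first chain carrier → ended chains A (k = 1.30 × 10⁸ M⁻¹ s⁻¹)

Ochre ends with 0% of its starting material, and its ended chains A stand at 52.3%, less than its toll of 60.0%. In green, the toll of 30.0% and the 15.3% of starting material left give 54.7% of product.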